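## The problem

Compound 17 is an achiral linear pentamer: five six-membered rings A to E are joined in a row by four CH2 bridges. Rings B, C and D are hexasubstituted butyrylphloroglucinols; rings A and E are butyrylfilicinic acid units, that is gem-dimethylated, enolised cyclohexanetriones. With no stereocentre to set, the task is one of sequence and regiochemistry. Ring C carries two equal bridges, rings B and D each carry one bridge to ring C and a different one to a filicinic acid ring, and every bridge lies between two hydroxylated carbons and meta to a butyryl group. Condensation of free phenols with formaldehyde equilibrates: a CH2 between two polyhydroxylated rings is cut and re-formed under acid (ipso-protonation, retro-Friedel–Crafts) and under base (quinone methide exchange), so it cannot be expected to give one defined five-ring sequence. This lability, the air sensitivity of the phenolates and the vinylogous acidity of rings A and E mean the free polyphenol should exist only in the last two operations of the main line. The enabling feature is that the two inner bridge carbons stand meta to one another on ring C, and each lies between two aryl carbons flanked by oxygen on both sides. Each can therefore be carried as the carbonyl carbon of a diaryl ketone, so ring C with both bridge carbons is an isophthaloyl unit. At that oxidation level the bridge cannot ionise and leave, and the ketone deactivates the ring it sits on, so bond formation stops after one event per outer ring.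

## Retrosynthesis

**Outer bridges (17 to 11 and 14).** The two bonds from the outer CH2 groups to the aromatic carbons of rings B and D are cut. This leaves the three-ring core 11 and two molecules of the methylene trione 16, which arises in the flask from the Mannich salt 15 of butyrylfilicinic acid 14. The electrophile is placed on the filicinic acid side because 14 has a single nucleophilic ring carbon, so 15 forms without ambiguity. Core 11 has exactly two nucleophilic ring CH positions, since ring C is fully substituted, so the number of caps is fixed by structure. The forward reaction must be a conjugate addition faster than transfer of the CH2 unit between partners, under conditions too mild to disturb the inner bridges.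

**Filicinic acid unit (14 to 13 to 12 and 8).** The two C–CH3 bonds at the quaternary carbon are cut, leading to phlorobutyrophenone 13, and the aryl–acyl bond of 13 is cut to phloroglucinol 12 and butyryl chloride 8. Both are classical operations on phloroglucinols; the dearomatising C-methylation is the one with a selectivity question.

**Unmasking (11 to 10).** Nine O–CH3 bonds are cut. Methyl is chosen because it alone survives the AlCl3 acylations and the acidic reduction. The price is one exhaustive BBr3 cleavage, placed after butyrylation so that every ring is deactivated by a chelated ketone when its hydroxyls are set free.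

**Butyryl groups (10 to 9 and 8; 9 to 7 and 8).** The three aryl–acyl bonds are cut in two stages: first the ring C ketone, leaving the bis-ketone 9 and one molecule of 8, then the two outer ketones, leaving 7 and two more molecules of 8. Bringing the butyryl groups in with the building blocks would put three more ketones into the reduction of the bridges. Added afterwards, they raise no regiochemical question within a ring: ring C of 7 has one CH, and rings B and D each have two equivalent CH positions. The acylation is divided because the two kinds of CH differ. Those of rings B and D lie between one methoxy group that can turn away and one that is buttressed by the benzyl arm. The CH of ring C lies between two methoxy groups that are each pressed towards it by a neighbouring benzyl arm. The open positions are therefore filled first, under mild conditions that stop at one acyl group per ring. The hindered position is then addressed on a substrate whose outer rings are already switched off, so it can be pushed without over-acylation.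

**Oxidation level (7 to 6).** The two bridge CH2 groups are traced back to the carbonyl groups of bis-benzophenone 6. No skeletal bond is cut; this change gives the key step an acyl electrophile in place of an ionisable benzyl one.

**Key disconnection (6 to 5 and 1).** The two bonds from the bridge carbonyls to rings B and D are cut, leaving both bridge carbons on ring C as the diacid chloride 5, with two molecules of 1,3,5-trimethoxybenzene 1 as nucleophile. The opposite cut, ring C as nucleophile towards two molecules of an aroyl chloride, would ask one trimethoxybenzene ring to be acylated twice, which the first ketone opposes. The chosen direction uses that same deactivation to stop each outer ring after one acylation. One symmetrical bis-electrophile and the cheapest possible nucleophile result.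

**Ring C building block (5 to 4 to 3 to 1).** The C–Cl bonds lead to diacid 4, the carboxyl oxygens to dialdehyde 3, and the two aryl–CHO bonds to 1. Two-fold Rieche formylation is preferred over Vilsmeier conditions, whose first iminium group would switch the ring off.

## Roads not taken

**Alternative 1:** The cut lies inside ring C: the bond from ring C to its butyryl carbonyl and the neighbouring aryl C–O bond are made together. The ortho-silyl aryl triflate A1, already carrying both benzyl arms with rings B and D, would be treated with CsF. The aryne so released would take up butyric acid A2 by attack of the carboxylate oxygen and shift of the acyl group to the aryl anion, giving the ortho-hydroxy ketone A3.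
- Merits: the methoxy group beside the aryne directs oxygen to the distal carbon and the acyl group next to the methoxy group, which is the orientation required. Ring C would receive its ketone without a Lewis acid touching the bridges. In this respect it is better than the chosen plan, which acylates the most hindered CH, that of ring C in 9, under AlCl3.
- Weak points: A1 is a hexasubstituted benzene whose adjacent silyl and triflate groups must be placed on a ring that already bears two benzyl arms, so the bridge problem has to be solved before the key step and several steps added after it. The acid O–H can protonate the aryl anion before the acyl shift, ending at an aryl butyrate. Rings B and D still need Friedel–Crafts butyrylation.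
- Comparison: the chosen plan sets against it a key step on commodity materials that also builds both bridges, and a route several steps shorter.

**Alternative 2:** Ring C is cut between its butyryl-bearing carbon and an oxygenated carbon. The open-chain tetracarbonyl ester A4 would cyclise under base by attack of its C-6 methylene on the ester carbon (Claisen/Dieckmann type), and enolisation would give the aromatic ring of A5.
- Merits: the route is biomimetic, ring C arrives with its butyryl group and three free hydroxyls, and the methoxymethyl ethers on rings B and D come off with mild acid. That deprotection is gentler than the ninefold BBr3 cleavage of the chosen plan.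
- Weak points: A4 needs two regioselective C-benzylations of a polyketide polyanion with highly ionisable 2,4,6-trioxygenated benzylic halides. It exists as a mixture of tautomers and diastereomers, and its cyclisation competes with aldol closure and with O-cyclisation to pyrones. Methoxymethyl ethers ortho to ketones are themselves acid-labile during the chain assembly.
- Comparison: the chosen plan answers with reactions whose outcome on this substitution pattern is predictable, and with starting materials that need no multistep preparation.

**Alternative 3:** The two bonds from ring C to the inner bridge carbons are cut. The dibromo ketone A6 would couple with two equivalents of the benzylic zinc chloride A7 under Pd(OAc)2 and a bulky biarylphosphine (Negishi coupling), giving A8, which is identical with compound 10 of the chosen route.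
- Merits: all three butyryl groups are in place and regiochemically fixed before the rings are joined, and neither a reduction nor a late acylation is needed. In regiochemical certainty this road is better than the chosen one.
- Weak points: each C–Br bond of A6 lies between two methoxy groups, so oxidative addition to zerovalent palladium and the second coupling are hindered. A7 must be made from a 2,4,6-trimethoxybenzylic halide, which ionises and self-condenses readily, and homocoupling during zinc insertion is likely. Preparing A6 and A7 takes about as many steps as the whole sequence to 10.
- Comparison: the chosen plan sets against it a metal-free, two-directional key step from stable partners, and keeps this coupling in mind as a different entry to 10.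

Key step: step 4

Assumption: 17 has no stereocentre, and rings A and E are drawn as one enol tautomer of a freely equilibrating set; all tautomers are treated as the same compound.

## Route

Step 1
Reactants: 1 1,3,5-trimethoxybenzene
Product: 3 2,4,6-trimethoxyisophthalaldehyde, via bis(chloro ether) 2 (not isolated)
Conditions: Cl2CHOMe (4 equiv), TiCl4 (4.5 equiv), CH2Cl2, −10 °C to rt; then ice-cold 1 M HCl
Reagents that add atoms: dichloromethyl methyl ether, COC(Cl)Cl; water, O
Why: Rieche formylation (electrophilic substitution by the chloro(methoxy)carbenium ion); the second formylation still finds a CH flanked by two methoxy groups, as in known two-fold Rieche formylations of phloroglucinol triethers, the third position is switched off by two formyl-type groups, and the chloro ether 2 hydrolyses to the dialdehyde on work-up.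

Step 2
Reactants: 3 2,4,6-trimethoxyisophthalaldehyde
Product: 4 2,4,6-trimethoxyisophthalic acid
Conditions: NaClO2, NaH2PO4, 2-methyl-2-butene (excess), t-BuOH/THF/H2O, 0 °C to rt; acidify to pH 2 at 0 °C
Reagents that add atoms: sodium chlorite, [Na+].[O-]Cl=O
Why: Pinnick oxidation converts both aryl aldehydes into acids without touching the ethers; the alkene scavenges HOCl so the remaining electron-rich ring CH is not chlorinated, and cold acidification avoids protodecarboxylation.

Step 3
Reactants: 4 2,4,6-trimethoxyisophthalic acid
Product: 5 2,4,6-trimethoxyisophthaloyl dichloride
Conditions: (COCl)2 (3 equiv), DMF (cat.), CH2Cl2, 0 °C to rt; evaporate, use crude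
Reagents that add atoms: oxalyl chloride, O=C(Cl)C(Cl)=O
Why: Acid chloride formation through the catalytic chloroiminium species, as practised for 2,4,6-trimethoxybenzoic acid; only gases are released, so the moisture-sensitive dichloride can be used without purification.

Step 4
Reactants: 5 2,4,6-trimethoxyisophthaloyl dichloride; 1 1,3,5-trimethoxybenzene (2 molecules, used in excess)
Product: 6 (2,4,6-trimethoxy-1,3-phenylene)bis[(2,4,6-trimethoxyphenyl)methanone]
Conditions: 1 (3 equiv), AlCl3 (2.5 equiv), CH2Cl2, −10 to 0 °C; poured onto ice/1 M HCl
Reagents that add atoms: none
Why: Friedel–Crafts acylation run in two directions from one bis-electrophile. AlCl3 ionises each C–Cl bond of 5 to an acylium ion that is stabilised by two ortho and one para methoxy groups and, being linear, is not shielded by them; it attacks 1, whose three ring CH positions are equivalent, and the Wheland intermediate loses a proton to give the ketone as its AlCl3 complex. The closest known reaction type is the AlCl3-mediated aroylation of 1,3,5-trimethoxybenzene to polymethoxybenzophenones, including the 2,2',4,4',6,6'-hexamethoxy pattern. No ring closes and no stereocentre forms. Mono-acylation of each outer ring is needed: the complexed aroyl group switches that ring off and 1 is in excess, so chains cannot grow. The electrophile must not acylate itself: the lone CH of 5 sits on a ring bearing two acyl chloride groups and is far less nucleophilic than 1. The methyl ethers must survive: low temperature, a small excess of AlCl3 and a cold acidic quench hold back chelation-assisted ortho-demethylation.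

Step 5
Reactants: 6 (2,4,6-trimethoxy-1,3-phenylene)bis[(2,4,6-trimethoxyphenyl)methanone]
Product: 7 1,3,5-trimethoxy-2,4-bis(2,4,6-trimethoxybenzyl)benzene
Conditions: Et3SiH (6 equiv), CF3CO2H, CH2Cl2, 0 °C to rt
Reagents that add atoms: none
Why: Ionic hydrogenation of electron-rich diaryl ketones: protonation, hydride transfer from Et3SiH, ionisation of the benzhydrol to a doubly benzylic cation stabilised by six methoxy groups, and a second hydride transfer; both ketones are of one kind and the aryl methyl ethers are inert.

Step 6
Reactants: 7 1,3,5-trimethoxy-2,4-bis(2,4,6-trimethoxybenzyl)benzene; 8 butyryl chloride (2 molecules)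
Product: 9 2,4-bis(3-butanoyl-2,4,6-trimethoxybenzyl)-1,3,5-trimethoxybenzene
Conditions: 8 (2.1 equiv) premixed with AlCl3 (2.3 equiv), added slowly to 7, CH2Cl2, −30 to −10 °C; ice/1 M HCl
Reagents that add atoms: none
Why: Friedel–Crafts acylation at the four equivalent CH positions of rings B and D, each flanked by one methoxy group that can turn away, whereas the lone CH of ring C lies between two methoxy groups buttressed by the benzyl arms and should react more slowly at low temperature with two equivalents of the acylium complex. The AlCl3-complexed ketone switches each outer ring off after its first acylation; any material that is also acylated on ring C is compound 10 and is carried forward with the product of step 7.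

Step 7
Reactants: 9 2,4-bis(3-butanoyl-2,4,6-trimethoxybenzyl)-1,3,5-trimethoxybenzene; 8 butyryl chloride
Product: 10 1-[3,5-bis(3-butanoyl-2,4,6-trimethoxybenzyl)-2,4,6-trimethoxyphenyl]butan-1-one
Conditions: 8 (1.5 equiv), AlCl3 (4 equiv), CH2Cl2, 0 °C to rt; ice/1 M HCl
Reagents that add atoms: none
Why: Friedel–Crafts acylation of the one remaining activated CH, that of ring C, which lies para and twice ortho to methoxy groups; both outer rings carry an AlCl3-complexed ketone and are deactivated, so the extra Lewis acid and the higher temperature needed at this hindered position should not bring a second acyl group onto ring B or D, and only one regioisomer is possible.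

Step 8
Reactants: 10 1-[3,5-bis(3-butanoyl-2,4,6-trimethoxybenzyl)-2,4,6-trimethoxyphenyl]butan-1-one
Product: 11 1-[3,5-bis(3-butanoyl-2,4,6-trihydroxybenzyl)-2,4,6-trihydroxyphenyl]butan-1-one
Conditions: BBr3 (15 equiv), CH2Cl2, −78 °C to rt; then ice-water, argon
Reagents that add atoms: none
Why: Lewis-acid cleavage of aryl methyl ethers with BBr3; the six ethers ortho to ketones are cleaved fast through chelates and the three para ethers follow at rt, while the butyryl group on every ring lowers its basicity and so disfavours ipso-protonation at the bridges.

Step 9
Reactants: 12 phloroglucinol; 8 butyryl chloride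
Product: 13 1-(2,4,6-trihydroxyphenyl)butan-1-one (phlorobutyrophenone)
Conditions: 8 (1.05 equiv), AlCl3 (3.5 equiv), CH2Cl2/MeNO2, rt to 40 °C; ice/1 M HCl
Reagents that add atoms: none
Why: Classical Friedel–Crafts C-acylation of phloroglucinol (any O-acyl material rearranges under the conditions); the chelated monoacyl product is deactivated against a second acylation.

Step 10
Reactants: 13 1-(2,4,6-trihydroxyphenyl)butan-1-one
Product: 14 2-butanoyl-3,5-dihydroxy-4,4-dimethylcyclohexa-2,5-dien-1-one (butyrylfilicinic acid)
Conditions: MeI (2.2 equiv), NaOMe (3.5 equiv), MeOH, 0 °C to rt; 1 M HCl; extraction into aqueous NaHCO3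
Reagents that add atoms: iodomethane, CI
Why: Dearomatising geminal C-methylation of an acylphloroglucinol polyanion with a soft electrophile in a protic medium, the standard entry to acylfilicinic acids; 14 is a much stronger acid than under- or ring-dimethylated phloroglucinols and should be separable from them by bicarbonate extraction.

Step 11
Reactants: 11 1-[3,5-bis(3-butanoyl-2,4,6-trihydroxybenzyl)-2,4,6-trihydroxyphenyl]butan-1-one; 14 butyrylfilicinic acid (2 molecules)
Product: 17 CNP0188003.0, 1-[3,5-bis({3-butanoyl-5-[(5-butanoyl-2,4-dihydroxy-3,3-dimethyl-6-oxocyclohexa-1,4-dien-1-yl)methyl]-2,4,6-trihydroxyphenyl}methyl)-2,4,6-trihydroxyphenyl]butan-1-one, via Mannich base hydroiodide 15 (not isolated), via methylene trione 16 (not isolated)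
Conditions: 14 (2.2 equiv), CH2=NMe2+ I− (2.2 equiv), MeCN, 0 °C to rt; then 11 (1 equiv), NaOAc (2.5 equiv), 45 °C, argon
Reagents that add atoms: N,N-dimethylmethyleneiminium iodide (Eschenmoser's salt), C=[N+](C)C.[I-]
Why: Mannich aminomethylation of 14 at its only free ring carbon gives 15; buffering with NaOAc triggers loss of dimethylamine to the methylene trione 16, which undergoes Friedel–Crafts-type conjugate addition at the single free ring carbon of rings B and D of 11, a known way of joining cyclic β-triketones to acylphloroglucinols through one carbon. Ring C has no free position, so exactly two caps add, and the near-neutral medium should leave the inner bridges untouched.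

## Compound list

1 | 1,3,5-trimethoxybenzene | COc1cc(OC)cc(OC)c1 | starting material
2 | 1,3-bis[chloro(methoxy)methyl]-2,4,6-trimethoxybenzene (mixture of stereoisomers) | COC(Cl)c1c(OC)cc(OC)c(C(Cl)OC)c1OC | intermediate
3 | 2,4,6-trimethoxyisophthalaldehyde | COc1cc(OC)c(C=O)c(OC)c1C=O | intermediate
4 | 2,4,6-trimethoxyisophthalic acid | COc1cc(OC)c(C(=O)O)c(OC)c1C(=O)O | intermediate
5 | 2,4,6-trimethoxyisophthaloyl dichloride | COc1cc(OC)c(C(Cl)=O)c(OC)c1C(Cl)=O | intermediate
6 | (2,4,6-trimethoxy-1,3-phenylene)bis[(2,4,6-trimethoxyphenyl)methanone] | COc1cc(OC)c(C(=O)c2c(OC)cc(OC)cc2OC)c(OC)c1C(=O)c1c(OC)cc(OC)cc1OC | intermediate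
7 | 1,3,5-trimethoxy-2,4-bis(2,4,6-trimethoxybenzyl)benzene | COc1cc(OC)c(Cc2c(OC)cc(OC)cc2OC)c(OC)c1Cc1c(OC)cc(OC)cc1OC | intermediate
8 | butyryl chloride | CCCC(=O)Cl | starting material
9 | 2,4-bis(3-butanoyl-2,4,6-trimethoxybenzyl)-1,3,5-trimethoxybenzene | COc1cc(OC)c(Cc2c(OC)cc(OC)c(C(=O)CCC)c2OC)c(OC)c1Cc1c(OC)cc(OC)c(C(=O)CCC)c1OC | intermediate
10 | 1-[3,5-bis(3-butanoyl-2,4,6-trimethoxybenzyl)-2,4,6-trimethoxyphenyl]butan-1-one | CCCC(=O)c1c(OC)cc(OC)c(Cc2c(OC)c(Cc3c(OC)cc(OC)c(C(=O)CCC)c3OC)c(OC)c(C(=O)CCC)c2OC)c1OC | intermediate
11 | 1-[3,5-bis(3-butanoyl-2,4,6-trihydroxybenzyl)-2,4,6-trihydroxyphenyl]butan-1-one | CCCC(=O)c1c(O)cc(O)c(Cc2c(O)c(Cc3c(O)cc(O)c(C(=O)CCC)c3O)c(O)c(C(=O)CCC)c2O)c1O | intermediate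
12 | phloroglucinol | Oc1cc(O)cc(O)c1 | starting material
13 | 1-(2,4,6-trihydroxyphenyl)butan-1-one | CCCC(=O)c1c(O)cc(O)cc1O | intermediate
14 | 2-butanoyl-3,5-dihydroxy-4,4-dimethylcyclohexa-2,5-dien-1-one (butyrylfilicinic acid) | CCCC(=O)C1=C(O)C(C)(C)C(O)=CC1=O | intermediate
15 | 2-butanoyl-6-[(dimethylamino)methyl]-3,5-dihydroxy-4,4-dimethylcyclohexa-2,5-dien-1-one hydroiodide | CCCC(=O)C1=C(O)C(C)(C)C(O)=C(C[NH+](C)C)C1=O.[I-] | intermediate
16 | 2-butanoyl-3-hydroxy-4,4-dimethyl-6-methylidenecyclohex-2-ene-1,5-dione | CCCC(=O)C1=C(O)C(C)(C)C(=O)C(=C)C1=O | intermediate
17 | CNP0188003.0 (pentamer A–CH2–B–CH2–C–CH2–D–CH2–E, no stereocentre) | CCCC(=O)C1=C(O)C(C)(C)C(O)=C(Cc2c(O)c(Cc3c(O)c(Cc4c(O)c(CC5=C(O)C(C)(C)C(O)=C(C(=O)CCC)C5=O)c(O)c(C(=O)CCC)c4O)c(O)c(C(=O)CCC)c3O)c(O)c(C(=O)CCC)c2O)C1=O | target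

## Step count and least certain steps

Total: 11 steps. Longest linear sequence: 9 steps (steps 1 to 8 and 11); steps 9 and 10 form the side branch to 14.

**Step 4 (key step).** The most likely failure is chelation-assisted loss of methyl groups from the methoxy groups ortho to the new carbonyls under AlCl3. The second risk is stalling after the first acylation, because the remaining acyl chloride sits on a ring already tied up as a ketone–AlCl3 complex. Partial O-demethylation can be repaired by exhaustive re-methylation of the crude product (Me2SO4, K2CO3, acetone). Fallback with reversed polarity: the route sets out from dialdehyde 3 and from 1. Lithiation of 1 (n-BuLi, THF, 0 °C) gives (2,4,6-trimethoxyphenyl)lithium F1, which adds to both formyl groups of 3 to give the bis-benzhydrol (2,4,6-trimethoxy-1,3-phenylene)bis[(2,4,6-trimethoxyphenyl)methanol] F2. Oxidation of F2 with MnO2 in CH2Cl2 returns to the route at 6.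

**Step 1.** Formylation may stop after the first formyl group, whose oxocarbenium or carbonyl form deactivates the ring. Fallback: setting out from phloroglucinol 12, two-fold Vilsmeier–Haack formylation (POCl3, DMF, dioxane) gives 2,4,6-trihydroxyisophthalaldehyde F3. Free hydroxyls keep the ring nucleophilic after the first formylation. O-Permethylation (Me2SO4, K2CO3, acetone, reflux) then rejoins the route at 3.

**Step 5.** Once a bridge is reduced it becomes a benzyl group on a very electron-rich ring. Ipso-protonation in CF3CO2H can then cut it, and the silane would reduce the fragments irreversibly. The reduction may also be slow at the stage of the highly stabilised cations. Fallback that forms the bridges directly at the CH2 level: setting out from 3, NaBH4 in MeOH gives (2,4,6-trimethoxy-1,3-phenylene)dimethanol F4. Benzylation of a large excess of 1 with F4 under catalytic Sc(OTf)3 in CH2Cl2 at 0 °C returns to the route at 7. The excess of 1 must then do the work that the ketone oxidation level does in the main route, which is why this is only the reserve.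

**Step 7.** The CH of ring C lies between two methoxy groups that are each buttressed by a benzyl arm, so the acylation may be slow. Forcing it with more AlCl3 or a higher temperature invites bridge scission by the HCl–AlCl3 pair and chelation-assisted loss of methyl groups ortho to the existing ketones. The demethylation alone would be tolerable, since step 8 removes every methyl group, but a freed phenol could be O-acylated. Fallback without acid, which replaces steps 6 and 7 together: setting out from 7, threefold directed ortho-lithiation (n-BuLi, TMEDA, THF, 0 °C; one lithium per ring at a CH between two methoxy groups) gives the trilithio derivative of 7 F5. Quenching with N-methoxy-N-methylbutanamide (three molecules) returns to the route at 10.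

**Step 8.** Cleavage of the three ethers para to the ketones may be incomplete, and HBr may cut the bridges once the phenols are free. Fallback by nucleophilic in place of Lewis-acid dealkylation: setting out from 10, NaSEt in DMF at 120 °C under argon removes the methyl groups by SN2 attack on carbon and returns to the route at 11 after acidification. It makes no new isolated compound.

**Step 11.** Directional control may be lost: the CH2 unit can pass from 15 to unreacted 14, which dimerises the filicinic acid, and the liberated amine can start base-induced exchange of the inner bridges. Fallback with the roles of the partners exchanged: setting out from 11, Eschenmoser's salt (2.2 equiv, MeCN, rt) gives the isolable bis-Mannich base 1-[3,5-bis({3-butanoyl-5-[(dimethylamino)methyl]-2,4,6-trihydroxyphenyl}methyl)-2,4,6-trihydroxyphenyl]butan-1-one F6, which has no free ring carbon. Heating F6 with 14 (2.5 equiv) in dioxane at 90 °C generates ortho-quinone methides on rings B and D, and the enol carbon of 14 traps them to give 17.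

## Further compounds

F1 | step 4 | (2,4,6-trimethoxyphenyl)lithium | [Li]c1c(OC)cc(OC)cc1OC
F2 | step 4 | (2,4,6-trimethoxy-1,3-phenylene)bis[(2,4,6-trimethoxyphenyl)methanol], mixture of diastereomers | COc1cc(OC)c(C(O)c2c(OC)cc(OC)cc2OC)c(OC)c1C(O)c1c(OC)cc(OC)cc1OC
F3 | step 1 | 2,4,6-trihydroxyisophthalaldehyde | O=Cc1c(O)cc(O)c(C=O)c1O
F4 | step 5 | (2,4,6-trimethoxy-1,3-phenylene)dimethanol | COc1cc(OC)c(CO)c(OC)c1CO
F5 | step 7 | trilithio derivative of 7 (one lithium per ring, each between two methoxy groups) | COc1c([Li])c(OC)c(Cc2c(OC)c([Li])c(OC)cc2OC)c(OC)c1Cc1c(OC)c([Li])c(OC)cc1OC
F0 | step 8 | none | none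
F6 | step 11 | 1-[3,5-bis({3-butanoyl-5-[(dimethylamino)methyl]-2,4,6-trihydroxyphenyl}methyl)-2,4,6-trihydroxyphenyl]butan-1-one | CCCC(=O)c1c(O)c(CN(C)C)c(O)c(Cc2c(O)c(Cc3c(O)c(CN(C)C)c(O)c(C(=O)CCC)c3O)c(O)c(C(=O)CCC)c2O)c1O
A1 | alternative 1 | 2,4-bis(3-butanoyl-2,4,6-trimethoxybenzyl)-3,5-dimethoxy-6-(trimethylsilyl)phenyl trifluoromethanesulfonate | CCCC(=O)c1c(OC)cc(OC)c(Cc2c(OC)c(Cc3c(OC)cc(OC)c(C(=O)CCC)c3OC)c(OC)c([Si](C)(C)C)c2OS(=O)(=O)C(F)(F)F)c1OC
A2 | alternative 1 | butyric acid | CCCC(=O)O
A3 | alternative 1 | 1-[3,5-bis(3-butanoyl-2,4,6-trimethoxybenzyl)-2-hydroxy-4,6-dimethoxyphenyl]butan-1-one | CCCC(=O)c1c(OC)cc(OC)c(Cc2c(OC)c(Cc3c(OC)cc(OC)c(C(=O)CCC)c3OC)c(OC)c(C(=O)CCC)c2O)c1OC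
A4 | alternative 2 | methyl 2,4-bis[3-butanoyl-2,4,6-tris(methoxymethoxy)benzyl]-3,5,7-trioxodecanoate, mixture of diastereomers and tautomers | COC(=O)C(Cc1c(OCOC)cc(OCOC)c(C(=O)CCC)c1OCOC)C(=O)C(Cc1c(OCOC)cc(OCOC)c(C(=O)CCC)c1OCOC)C(=O)CC(=O)CCC
A5 | alternative 2 | 1-{3,5-bis[3-butanoyl-2,4,6-tris(methoxymethoxy)benzyl]-2,4,6-trihydroxyphenyl}butan-1-one | CCCC(=O)c1c(O)c(Cc2c(OCOC)cc(OCOC)c(C(=O)CCC)c2OCOC)c(O)c(Cc2c(OCOC)cc(OCOC)c(C(=O)CCC)c2OCOC)c1O
A6 | alternative 3 | 1-(3,5-dibromo-2,4,6-trimethoxyphenyl)butan-1-one | CCCC(=O)c1c(OC)c(Br)c(OC)c(Br)c1OC
A7 | alternative 3 | (3-butanoyl-2,4,6-trimethoxybenzyl)zinc chloride | CCCC(=O)c1c(OC)cc(OC)c(C[Zn]Cl)c1OC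
A8 | alternative 3 | 1-[3,5-bis(3-butanoyl-2,4,6-trimethoxybenzyl)-2,4,6-trimethoxyphenyl]butan-1-one (identical with 10) | CCCC(=O)c1c(OC)cc(OC)c(Cc2c(OC)c(Cc3c(OC)cc(OC)c(C(=O)CCC)c3OC)c(OC)c(C(=O)CCC)c2OC)c1OC
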